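**Retrosynthetic overview**

1. The last C–C bond made is the sp2–sp2 bond C12'–C13' of target 41 (carotenoid numbering). It joins the C29 hexaenyl iodide 27 (iodine on the methyl-bearing C13') to the C21 dienyne 38 (terminal alkyne C11'≡C12'). Silyl ether cleavage then ends the route.
2. Feature that makes the key step possible: the diene C11'H=C12'H–C13'(CH3)=C14'H, an (E)-disubstituted alkene bonded through C12' to a methyl-bearing sp2 carbon. C11'=C12' is carried one oxidation level higher as a terminal alkyne and becomes the E-alkene by syn-hydrozirconation in the flask that forms C12'–C13'. Because C13 and C13' are related by the twofold pseudo-symmetry about C15=C15', one C8 bis-iodide 25 (from (E)-1,2-dichloroethene and propyne by two successive Sonogashira couplings) serves both sides.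
3. 27 comes from the ring A dienyne 19 and 25 by the same hydrozirconation/Negishi reaction at C12–C13. 19 and 38 each come from a Julia–Kocienski union (C7=C8) of a ring sulfone with enynal 16.
4. Neither six-membered ring is built; both come from enone 1 via dienone 2. One copper-catalysed asymmetric conjugate addition sets C2 and C2' (common intermediate 7). C6 and C6' diverge through a temporary carbinol at C4 (cis by Luche, trans by CBS reduction), which a Still–Wittig [2,3]-shift relays to C6 while moving the ring double bond to C4=C5 and erasing itself.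

Key step: step 26

Assumption: read with carotenoid numbering, the SMILES encodes (2S,6R,2'R,6'S) — C2 and C2' have the same configuration in space, C6 and C6' are epimeric (side chain and polyene cis on ring A, trans on ring B), and all chain double bonds and the hydroxylated side-chain double bond are E; compounds marked starting material and the reagents are taken as purchasable.

**Route**

Step 1
Reactants: 1 2,4,4-trimethylcyclohex-2-en-1-one
Product: 2 2,4,4-trimethylcyclohexa-2,5-dien-1-one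
Conditions: DDQ (1.5 equiv), 1,4-dioxane, reflux
Reagents that add atoms: none
Why: Dehydrogenation of the enone with DDQ (hydride abstraction from the dienol) should give the cross-conjugated dienone, which cannot aromatise because C4 is quaternary.

Step 2
Reactants: 3 4-bromo-2-methylbut-1-ene
Product: 4 (3-methylbut-3-en-1-yl)magnesium bromide
Conditions: Mg turnings, I2 (cat.), Et2O, rt → gentle reflux; titrated and used as solution
Reagents that add atoms: magnesium, [Mg]
Why: Grignard formation by insertion of magnesium into the primary C–Br bond; the homoallylic reagent keeps its skeleton because ring closure to the cyclopropylmethyl isomer and reopening return the same 3-methylbut-3-enyl group.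

Step 3
Reactants: 2 2,4,4-trimethylcyclohexa-2,5-dien-1-one; 4 (3-methylbut-3-en-1-yl)magnesium bromide
Product: 6 (5S)-2,4,4-trimethyl-5-(3-methylbut-3-en-1-yl)cyclohex-2-en-1-one, via bromomagnesium enolate 5 (not isolated)
Conditions: CuBr·SMe2 (5 mol%), 1-[2-(diphenylphosphino)ferrocenyl]ethyldicyclohexylphosphine (Josiphos ligand, 6 mol%), t-BuOMe, −75 °C, slow addition of 4 (1.2 equiv); aq NH4Cl
Reagents that add atoms: none
Why: Copper-catalysed enantioselective conjugate addition of a Grignard reagent with a ferrocenyl diphosphine ligand, a reaction type known for cyclohex-2-enones and for homoallylic Grignard reagents: the unsubstituted C5=C6 arm should react in preference to the α-methylated arm, slow addition at low temperature should suppress uncatalysed 1,2-addition, and the ligand enantiomer is chosen to add the alkyl group to the enantiotopic face that gives (5S), the centre that becomes C2 and C2'.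

Step 4
Reactants: 6 (5S)-2,4,4-trimethyl-5-(3-methylbut-3-en-1-yl)cyclohex-2-en-1-one
Product: 7 (5S)-2,4,4-trimethyl-5-(3-methylbut-2-en-1-yl)cyclohex-2-en-1-one
Conditions: CoCl(salen) [salen = N,N'-bis(3,5-di-tert-butylsalicylidene)ethane-1,2-diaminate] (5 mol%), PhSiH3 (5 mol%), benzene, rt
Reagents that add atoms: none
Why: Cobalt-hydride hydrogen-atom-transfer isomerisation should move the 1,1-disubstituted double bond by one position into the more stable trisubstituted (prenyl) position and leave the enone and C5 untouched.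

Step 5
Reactants: 7 (5S)-2,4,4-trimethyl-5-(3-methylbut-2-en-1-yl)cyclohex-2-en-1-one
Product: 8 (1R,5S)-2,4,4-trimethyl-5-(3-methylbut-2-en-1-yl)cyclohex-2-en-1-ol
Conditions: NaBH4, CeCl3·7H2O, MeOH, −78 → 0 °C
Reagents that add atoms: none
Why: Luche 1,2-reduction: hydride should attack C1 anti to the C5 side chain, as in 5-substituted cyclohex-2-enones, which sets the temporary carbinol (1R) cis to the side chain.

Step 6
Reactants: 8 (1R,5S)-2,4,4-trimethyl-5-(3-methylbut-2-en-1-yl)cyclohex-2-en-1-ol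
Product: 9 tributyl({[(1R,5S)-2,4,4-trimethyl-5-(3-methylbut-2-en-1-yl)cyclohex-2-en-1-yl]oxy}methyl)stannane
Conditions: KH, 18-crown-6 (cat.), THF, 0 °C; Bu3SnCH2I, rt
Reagents that add atoms: (iodomethyl)tributylstannane, CCCC[Sn](CCCC)(CCCC)CI
Why: Williamson etherification of the potassium alkoxide with the primary iodide installs the stannylmethyl group needed for the Still–Wittig rearrangement.

Step 7
Reactants: 9 tributyl({[(1R,5S)-2,4,4-trimethyl-5-(3-methylbut-2-en-1-yl)cyclohex-2-en-1-yl]oxy}methyl)stannane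
Product: 11 [(1R,5S)-2,6,6-trimethyl-5-(3-methylbut-2-en-1-yl)cyclohex-2-en-1-yl]methanol, via lithiomethyl ether 10 (not isolated)
Conditions: n-BuLi (1.2 equiv), THF, −78 → −30 °C; aq NH4Cl
Reagents that add atoms: none
Why: Tin–lithium exchange followed by Still–Wittig [2,3]-sigmatropic rearrangement: the CH2O unit is transferred suprafacially from O–C1 to C3, so the C1 carbinol sets the new stereocentre (carotenoid C6, R) cis to the prenyl group while the double bond moves to the C4=C5 position and the carbinol stereocentre disappears.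

Step 8
Reactants: 11 [(1R,5S)-2,6,6-trimethyl-5-(3-methylbut-2-en-1-yl)cyclohex-2-en-1-yl]methanol
Product: 12 1-phenyl-5-({[(1R,5S)-2,6,6-trimethyl-5-(3-methylbut-2-en-1-yl)cyclohex-2-en-1-yl]methyl}sulfanyl)-1H-tetrazole
Conditions: 1-phenyl-1H-tetrazole-5-thiol, PPh3, DIAD, THF, 0 °C → rt
Reagents that add atoms: 1-phenyl-1H-tetrazole-5-thiol, Sc1nnnn1-c1ccccc1
Why: Mitsunobu thioetherification of the primary alcohol with the acidic tetrazole thiol; no stereocentre is involved.

Step 9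
Reactants: 12 1-phenyl-5-({[(1R,5S)-2,6,6-trimethyl-5-(3-methylbut-2-en-1-yl)cyclohex-2-en-1-yl]methyl}sulfanyl)-1H-tetrazole
Product: 13 1-phenyl-5-({[(1R,5S)-2,6,6-trimethyl-5-(3-methylbut-2-en-1-yl)cyclohex-2-en-1-yl]methyl}sulfonyl)-1H-tetrazole
Conditions: (NH4)6Mo7O24·4H2O (10 mol%), 30% aq H2O2, EtOH, 0 °C → rt
Reagents that add atoms: hydrogen peroxide, OO
Why: Molybdate-catalysed oxidation of the sulfide to the sulfone, the standard entry to Julia–Kocienski reagents, should be much faster than epoxidation of the trisubstituted alkenes.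

Step 10
Reactants: 14 3-(trimethylsilyl)prop-2-ynal; 15 2-(triphenyl-λ5-phosphanylidene)propanal
Product: 16 (2E)-2-methyl-5-(trimethylsilyl)pent-2-en-4-ynal
Conditions: CH2Cl2, rt
Reagents that add atoms: none
Why: Wittig olefination with a stabilised α-methylated ylide should give the (E)-enal (the later C9=C10 geometry) and stop after one homologation because the product enal is less electrophilic than the ynal.

Step 11
Reactants: 13 1-phenyl-5-({[(1R,5S)-2,6,6-trimethyl-5-(3-methylbut-2-en-1-yl)cyclohex-2-en-1-yl]methyl}sulfonyl)-1H-tetrazole; 16 (2E)-2-methyl-5-(trimethylsilyl)pent-2-en-4-ynal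
Product: 18 trimethyl{(3E,5E)-4-methyl-6-[(1R,5S)-2,6,6-trimethyl-5-(3-methylbut-2-en-1-yl)cyclohex-2-en-1-yl]hexa-3,5-dien-1-yn-1-yl}silane, via potassium sulfonyl carbanion 17 (not isolated)
Conditions: KN(SiMe3)2, DME, −60 °C; 16, −60 °C → rt
Reagents that add atoms: none
Why: Julia–Kocienski olefination: addition of the metalated tetrazolyl sulfone to the enal, Smiles rearrangement and loss of SO2 and tetrazolone should give the (E)-C7=C8 alkene, the branched groups on both sides reinforcing the E preference.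

Step 12
Reactants: 18 trimethyl{(3E,5E)-4-methyl-6-[(1R,5S)-2,6,6-trimethyl-5-(3-methylbut-2-en-1-yl)cyclohex-2-en-1-yl]hexa-3,5-dien-1-yn-1-yl}silane
Product: 19 (3E,5E)-4-methyl-6-[(1R,5S)-2,6,6-trimethyl-5-(3-methylbut-2-en-1-yl)cyclohex-2-en-1-yl]hexa-3,5-dien-1-yne
Conditions: K2CO3, MeOH, rt
Reagents that add atoms: none
Why: Base-catalysed methanolysis of the alkynyl–silicon bond frees the terminal alkyne.

Step 13
Reactants: 20 (E)-1,2-dichloroethene; 21 propyne
Product: 22 (1E)-1-chloropent-1-en-3-yne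
Conditions: 20 (5 equiv), Pd(PPh3)4 (5 mol%), CuI (10 mol%), n-BuNH2, Et2O, 0 °C → rt; distilled and used as solution
Reagents that add atoms: none
Why: Sonogashira coupling of one C–Cl bond with retention of the (E)-geometry; the large excess of the dichloride should hold the reaction at the mono-coupled chloroenyne, which is freed from the volatile dichloride by distillation.

Step 14
Reactants: 22 (1E)-1-chloropent-1-en-3-yne; 21 propyne
Product: 23 (4E)-octa-4-ene-2,6-diyne
Conditions: PdCl2(PhCN)2 (5 mol%), CuI (10 mol%), piperidine, rt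
Reagents that add atoms: none
Why: Second Sonogashira coupling, under conditions used for alkenyl chlorides of the chloroenyne type, should replace the remaining chlorine with retention and give the symmetric (E)-enediyne that holds C13 to C13'.

Step 15
Reactants: 23 (4E)-octa-4-ene-2,6-diyne
Product: 25 (2E,4E,6E)-2,7-diiodoocta-2,4,6-triene, via dialkenyl bis(zirconocene chloride) 24 (not isolated)
Conditions: Cp2Zr(H)Cl (3 equiv), THF, rt → 40 °C, dark; I2, 0 °C
Reagents that add atoms: iodine, II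
Why: Double syn-hydrozirconation followed by iodinolysis with retention: with excess Cp2Zr(H)Cl the zirconium should settle on the less hindered methyl-bearing alkyne carbons (C13 and C13'), which fixes both trisubstituted alkenes as E.

Step 16
Reactants: 19 (3E,5E)-4-methyl-6-[(1R,5S)-2,6,6-trimethyl-5-(3-methylbut-2-en-1-yl)cyclohex-2-en-1-yl]hexa-3,5-dien-1-yne; 25 (2E,4E,6E)-2,7-diiodoocta-2,4,6-triene
Product: 27 (2E,4E,6E,8E,10E,12E)-2-iodo-7,11-dimethyl-13-[(1R,5S)-2,6,6-trimethyl-5-(3-methylbut-2-en-1-yl)cyclohex-2-en-1-yl]trideca-2,4,6,8,10,12-hexaene, via alkenylzirconocene chloride 26 (not isolated)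
Conditions: Cp2Zr(H)Cl (1.2 equiv), THF, rt, dark; then added to 25 (3 equiv), Pd(PPh3)4 (5 mol%), ZnCl2 (0.5 equiv), THF, 0 °C → rt
Reagents that add atoms: none
Why: Hydrozirconation of the terminal alkyne and Negishi-type Pd/Zn-catalysed alkenyl–alkenyl coupling with retention of both geometries; a threefold excess of the symmetric bis-iodide and inverse addition should hold the reaction at mono-coupling, unreacted 25 being recovered.

Step 17
Reactants: 7 (5S)-2,4,4-trimethyl-5-(3-methylbut-2-en-1-yl)cyclohex-2-en-1-one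
Product: 28 (5S)-5-[(2E)-4-hydroxy-3-methylbut-2-en-1-yl]-2,4,4-trimethylcyclohex-2-en-1-one
Conditions: SeO2 (0.3 equiv), t-BuOOH (3 equiv), salicylic acid (10 mol%), CH2Cl2, rt
Reagents that add atoms: tert-butyl hydroperoxide, CC(C)(C)OO; selenium dioxide, O=[Se]=O
Why: Selenium dioxide allylic oxidation (ene reaction then [2,3]-shift, the selenium being reoxidised by t-BuOOH) is selective for the (E)-methyl group of a trisubstituted prenyl alkene, and the electron-poor enone alkene should not react, so the (E)-allylic alcohol is made at this stage before the ring alkene becomes electron-rich.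

Step 18
Reactants: 28 (5S)-5-[(2E)-4-hydroxy-3-methylbut-2-en-1-yl]-2,4,4-trimethylcyclohex-2-en-1-one
Product: 29 (5S)-5-[(2E)-4-{[tert-butyl(dimethyl)silyl]oxy}-3-methylbut-2-en-1-yl]-2,4,4-trimethylcyclohex-2-en-1-one
Conditions: TBSCl, imidazole, DMF, 0 °C → rt
Reagents that add atoms: tert-butyl(chloro)dimethylsilane, CC(C)(C)[Si](C)(C)Cl
Why: Silylation of the primary allylic alcohol protects it against the bases and organometallic reagents of steps 20 to 26.

Step 19
Reactants: 29 (5S)-5-[(2E)-4-{[tert-butyl(dimethyl)silyl]oxy}-3-methylbut-2-en-1-yl]-2,4,4-trimethylcyclohex-2-en-1-one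
Product: 30 (1S,5S)-5-[(2E)-4-{[tert-butyl(dimethyl)silyl]oxy}-3-methylbut-2-en-1-yl]-2,4,4-trimethylcyclohex-2-en-1-ol
Conditions: (R)-2-methyl-CBS-oxazaborolidine (0.5 equiv), catecholborane (1.5 equiv), toluene, −78 °C; aq NaOH
Reagents that add atoms: none
Why: CBS reduction under catalyst control: with the α-methylated alkene arm as the large group, the (R)-oxazaborolidine should deliver hydride to the face that gives the (1S)-carbinol trans to the C5 side chain, against the cis preference of the substrate, and catecholborane is used because it does not hydroborate the side-chain alkene.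

Step 20
Reactants: 30 (1S,5S)-5-[(2E)-4-{[tert-butyl(dimethyl)silyl]oxy}-3-methylbut-2-en-1-yl]-2,4,4-trimethylcyclohex-2-en-1-ol
Product: 31 tributyl({[(1S,5S)-5-[(2E)-4-{[tert-butyl(dimethyl)silyl]oxy}-3-methylbut-2-en-1-yl]-2,4,4-trimethylcyclohex-2-en-1-yl]oxy}methyl)stannane
Conditions: KH, 18-crown-6 (cat.), THF, 0 °C; Bu3SnCH2I, rt
Reagents that add atoms: (iodomethyl)tributylstannane, CCCC[Sn](CCCC)(CCCC)CI
Why: Williamson etherification as in step 6; the silyl ether is stable to KH.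

Step 21
Reactants: 31 tributyl({[(1S,5S)-5-[(2E)-4-{[tert-butyl(dimethyl)silyl]oxy}-3-methylbut-2-en-1-yl]-2,4,4-trimethylcyclohex-2-en-1-yl]oxy}methyl)stannane
Product: 33 {(1S,5R)-5-[(2E)-4-{[tert-butyl(dimethyl)silyl]oxy}-3-methylbut-2-en-1-yl]-2,6,6-trimethylcyclohex-2-en-1-yl}methanol, via lithiomethyl ether 32 (not isolated)
Conditions: n-BuLi (1.2 equiv), THF, −78 → −30 °C; aq NH4Cl
Reagents that add atoms: none
Why: Still–Wittig [2,3]-sigmatropic rearrangement as in step 7: suprafacial transfer from the trans-configured C1–O bond sets C6' (S) trans to the side chain, the only stereochemical difference between ring B and ring A.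

Step 22
Reactants: 33 {(1S,5R)-5-[(2E)-4-{[tert-butyl(dimethyl)silyl]oxy}-3-methylbut-2-en-1-yl]-2,6,6-trimethylcyclohex-2-en-1-yl}methanol
Product: 34 5-[({(1S,5R)-5-[(2E)-4-{[tert-butyl(dimethyl)silyl]oxy}-3-methylbut-2-en-1-yl]-2,6,6-trimethylcyclohex-2-en-1-yl}methyl)sulfanyl]-1-phenyl-1H-tetrazole
Conditions: 1-phenyl-1H-tetrazole-5-thiol, PPh3, DIAD, THF, 0 °C → rt
Reagents that add atoms: 1-phenyl-1H-tetrazole-5-thiol, Sc1nnnn1-c1ccccc1
Why: Mitsunobu thioetherification as in step 8.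

Step 23
Reactants: 34 5-[({(1S,5R)-5-[(2E)-4-{[tert-butyl(dimethyl)silyl]oxy}-3-methylbut-2-en-1-yl]-2,6,6-trimethylcyclohex-2-en-1-yl}methyl)sulfanyl]-1-phenyl-1H-tetrazole
Product: 35 5-[({(1S,5R)-5-[(2E)-4-{[tert-butyl(dimethyl)silyl]oxy}-3-methylbut-2-en-1-yl]-2,6,6-trimethylcyclohex-2-en-1-yl}methyl)sulfonyl]-1-phenyl-1H-tetrazole
Conditions: (NH4)6Mo7O24·4H2O (10 mol%), 30% aq H2O2, EtOH, 0 °C → rt
Reagents that add atoms: hydrogen peroxide, OO
Why: Molybdate-catalysed sulfide-to-sulfone oxidation as in step 9; the silyl ether should survive the near-neutral medium.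

Step 24
Reactants: 35 5-[({(1S,5R)-5-[(2E)-4-{[tert-butyl(dimethyl)silyl]oxy}-3-methylbut-2-en-1-yl]-2,6,6-trimethylcyclohex-2-en-1-yl}methyl)sulfonyl]-1-phenyl-1H-tetrazole; 16 (2E)-2-methyl-5-(trimethylsilyl)pent-2-en-4-ynal
Product: 37 tert-butyl(dimethyl){[(2E)-2-methyl-4-{(1R,5S)-4,6,6-trimethyl-5-[(1E,3E)-3-methyl-6-(trimethylsilyl)hexa-1,3-dien-5-yn-1-yl]cyclohex-3-en-1-yl}but-2-en-1-yl]oxy}silane, via potassium sulfonyl carbanion 36 (not isolated)
Conditions: KN(SiMe3)2, DME, −60 °C; 16, −60 °C → rt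
Reagents that add atoms: none
Why: Julia–Kocienski olefination as in step 11 should give the (E)-C7'=C8' alkene.

Step 25
Reactants: 37 tert-butyl(dimethyl){[(2E)-2-methyl-4-{(1R,5S)-4,6,6-trimethyl-5-[(1E,3E)-3-methyl-6-(trimethylsilyl)hexa-1,3-dien-5-yn-1-yl]cyclohex-3-en-1-yl}but-2-en-1-yl]oxy}silane
Product: 38 tert-butyl(dimethyl){[(2E)-2-methyl-4-{(1R,5S)-4,6,6-trimethyl-5-[(1E,3E)-3-methylhexa-1,3-dien-5-yn-1-yl]cyclohex-3-en-1-yl}but-2-en-1-yl]oxy}silane
Conditions: K2CO3, MeOH, rt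
Reagents that add atoms: none
Why: Base-catalysed methanolysis removes only the alkynyl silyl group, the silyl ether on oxygen being stable to K2CO3 in methanol.

Step 26
Reactants: 38 tert-butyl(dimethyl){[(2E)-2-methyl-4-{(1R,5S)-4,6,6-trimethyl-5-[(1E,3E)-3-methylhexa-1,3-dien-5-yn-1-yl]cyclohex-3-en-1-yl}but-2-en-1-yl]oxy}silane; 27 (2E,4E,6E,8E,10E,12E)-2-iodo-7,11-dimethyl-13-[(1R,5S)-2,6,6-trimethyl-5-(3-methylbut-2-en-1-yl)cyclohex-2-en-1-yl]trideca-2,4,6,8,10,12-hexaene
Product: 40 O-tert-butyl(dimethyl)silyl ether of the target, via alkenylzirconocene chloride 39 (not isolated)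
Conditions: Cp2Zr(H)Cl (1.2 equiv), THF, rt, dark; then 27 (1.0 equiv), Pd(PPh3)4 (5 mol%), ZnCl2 (0.5 equiv), THF, rt, argon, dark
Reagents that add atoms: none
Why: Syn-addition of Cp2Zr(H)Cl across the terminal C11'≡C12' alkyne of 38 should give the (E)-alkenylzirconocene 39 with zirconium on C12'; zerovalent palladium inserts into the C13'–I bond of 27, the alkenyl group passes from zirconium through zinc to palladium, and reductive elimination forms the C12'–C13' bond with retention at both alkenes. The closest known reaction type is the hydrozirconation/Negishi alkenyl–alkenyl coupling under Pd/Zn double catalysis, which is established for stereodefined conjugated dienes and polyenes. No ring is closed and no stereocentre is formed: the new C11'=C12' alkene is E because H and Zr add to the same side, and the C13'=C14' geometry is carried over from 27. The step needs chemoselectivity for the terminal alkyne over the trisubstituted ring and side-chain alkenes and the conjugated internal alkenes, which their substitution secures, and coupling at the single C–I bond present. The silyl ether keeps the hydroxyl from quenching the organometallic intermediates, and light and air are excluded to protect the polyene. In one flask a dienyne and a hexaenyl iodide become the complete all-E nonaene carrying all four stereocentres.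

Step 27
Reactants: 40 O-tert-butyl(dimethyl)silyl ether of the target
Product: 41 (2S,6R,2'R,6'S)-2'-[(2E)-4-hydroxy-3-methylbut-2-en-1-yl]-2-(3-methylbut-2-en-1-yl)-ε,ε-carotene (CNP0304855.1)
Conditions: Bu4NF, AcOH (buffer), THF, 0 °C → rt, dark
Reagents that add atoms: none
Why: Fluoride-mediated cleavage of the primary silyl ether under buffered conditions should free the allylic alcohol without touching the polyene.

**Compound list**

1 | 2,4,4-trimethylcyclohex-2-en-1-one | CC1=CC(C)(C)CCC1=O | starting material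
2 | 2,4,4-trimethylcyclohexa-2,5-dien-1-one | CC1=CC(C)(C)C=CC1=O | intermediate
3 | 4-bromo-2-methylbut-1-ene | C=C(C)CCBr | starting material
4 | (3-methylbut-3-en-1-yl)magnesium bromide | C=C(C)CC[Mg]Br | intermediate
5 | bromomagnesium (3S)-4,4,6-trimethyl-3-(3-methylbut-3-en-1-yl)cyclohexa-1,5-dien-1-olate (magnesium enolate of 6) | Br[Mg]OC1=C[C@H](CCC(C)=C)C(C)(C)C=C1C | intermediate
6 | (5S)-2,4,4-trimethyl-5-(3-methylbut-3-en-1-yl)cyclohex-2-en-1-one | O=C1C(C)=CC(C)(C)[C@@H](CCC(C)=C)C1 | intermediate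
7 | (5S)-2,4,4-trimethyl-5-(3-methylbut-2-en-1-yl)cyclohex-2-en-1-one | O=C1C(C)=CC(C)(C)[C@@H](CC=C(C)C)C1 | intermediate
8 | (1R,5S)-2,4,4-trimethyl-5-(3-methylbut-2-en-1-yl)cyclohex-2-en-1-ol (OH cis to the prenyl group) | O[C@H]1C(C)=CC(C)(C)[C@@H](CC=C(C)C)C1 | intermediate
9 | tributyl({[(1R,5S)-2,4,4-trimethyl-5-(3-methylbut-2-en-1-yl)cyclohex-2-en-1-yl]oxy}methyl)stannane | CCCC[Sn](CCCC)(CCCC)CO[C@H]1C(C)=CC(C)(C)[C@@H](CC=C(C)C)C1 | intermediate
10 | ({[(1R,5S)-2,4,4-trimethyl-5-(3-methylbut-2-en-1-yl)cyclohex-2-en-1-yl]oxy}methyl)lithium | [Li]CO[C@H]1C(C)=CC(C)(C)[C@@H](CC=C(C)C)C1 | intermediate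
11 | [(1R,5S)-2,6,6-trimethyl-5-(3-methylbut-2-en-1-yl)cyclohex-2-en-1-yl]methanol (CH2OH cis to the prenyl group) | CC(C)=CC[C@H]1CC=C(C)[C@@H](CO)C1(C)C | intermediate
12 | 1-phenyl-5-({[(1R,5S)-2,6,6-trimethyl-5-(3-methylbut-2-en-1-yl)cyclohex-2-en-1-yl]methyl}sulfanyl)-1H-tetrazole | CC(C)=CC[C@H]1CC=C(C)[C@@H](CSc2nnnn2-c2ccccc2)C1(C)C | intermediate
13 | 1-phenyl-5-({[(1R,5S)-2,6,6-trimethyl-5-(3-methylbut-2-en-1-yl)cyclohex-2-en-1-yl]methyl}sulfonyl)-1H-tetrazole | CC(C)=CC[C@H]1CC=C(C)[C@@H](CS(=O)(=O)c2nnnn2-c2ccccc2)C1(C)C | intermediate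
14 | 3-(trimethylsilyl)prop-2-ynal | C[Si](C)(C)C#CC=O | starting material
15 | 2-(triphenyl-λ5-phosphanylidene)propanal | CC(C=O)=P(c1ccccc1)(c1ccccc1)c1ccccc1 | starting material
16 | (2E)-2-methyl-5-(trimethylsilyl)pent-2-en-4-ynal | O=C/C(C)=C/C#C[Si](C)(C)C | intermediate
17 | potassium α-sulfonyl carbanion of 13 | CC(C)=CC[C@H]1CC=C(C)[C@@H](C([K])S(=O)(=O)c2nnnn2-c2ccccc2)C1(C)C | intermediate
18 | trimethyl{(3E,5E)-4-methyl-6-[(1R,5S)-2,6,6-trimethyl-5-(3-methylbut-2-en-1-yl)cyclohex-2-en-1-yl]hexa-3,5-dien-1-yn-1-yl}silane | CC(C)=CC[C@H]1CC=C(C)[C@@H](/C=C/C(C)=C/C#C[Si](C)(C)C)C1(C)C | intermediate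
19 | (3E,5E)-4-methyl-6-[(1R,5S)-2,6,6-trimethyl-5-(3-methylbut-2-en-1-yl)cyclohex-2-en-1-yl]hexa-3,5-dien-1-yne (ring A C21 dienyne) | CC(C)=CC[C@H]1CC=C(C)[C@@H](/C=C/C(C)=C/C#C)C1(C)C | intermediate
20 | (E)-1,2-dichloroethene | Cl/C=C/Cl | starting material
21 | propyne | CC#C | starting material
22 | (1E)-1-chloropent-1-en-3-yne | CC#C/C=C/Cl | intermediate
23 | (4E)-octa-4-ene-2,6-diyne | CC#C/C=C/C#CC | intermediate
24 | [(2E,4E,6E)-octa-2,4,6-triene-2,7-diyl]bis[chlorobis(cyclopentadienyl)zirconium] | C/C([Zr](Cl)(C1C=CC=C1)C1C=CC=C1)=C\C=C\C=C(/C)[Zr](Cl)(C1C=CC=C1)C1C=CC=C1 | intermediate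
25 | (2E,4E,6E)-2,7-diiodoocta-2,4,6-triene | C/C(I)=C\C=C\C=C(/C)I | intermediate
26 | chlorobis(cyclopentadienyl){(1E,3E,5E)-4-methyl-6-[(1R,5S)-2,6,6-trimethyl-5-(3-methylbut-2-en-1-yl)cyclohex-2-en-1-yl]hexa-1,3,5-trien-1-yl}zirconium | CC(C)=CC[C@H]1CC=C(C)[C@@H](/C=C/C(C)=C/C=C/[Zr](Cl)(C2C=CC=C2)C2C=CC=C2)C1(C)C | intermediate
27 | (2E,4E,6E,8E,10E,12E)-2-iodo-7,11-dimethyl-13-[(1R,5S)-2,6,6-trimethyl-5-(3-methylbut-2-en-1-yl)cyclohex-2-en-1-yl]trideca-2,4,6,8,10,12-hexaene (C29 iodide) | CC(C)=CC[C@H]1CC=C(C)[C@@H](/C=C/C(C)=C/C=C/C(C)=C/C=C/C=C(\C)I)C1(C)C | intermediate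
28 | (5S)-5-[(2E)-4-hydroxy-3-methylbut-2-en-1-yl]-2,4,4-trimethylcyclohex-2-en-1-one | O=C1C(C)=CC(C)(C)[C@@H](C/C=C(\C)CO)C1 | intermediate
29 | (5S)-5-[(2E)-4-{[tert-butyl(dimethyl)silyl]oxy}-3-methylbut-2-en-1-yl]-2,4,4-trimethylcyclohex-2-en-1-one | O=C1C(C)=CC(C)(C)[C@@H](C/C=C(\C)CO[Si](C)(C)C(C)(C)C)C1 | intermediate
30 | (1S,5S)-5-[(2E)-4-{[tert-butyl(dimethyl)silyl]oxy}-3-methylbut-2-en-1-yl]-2,4,4-trimethylcyclohex-2-en-1-ol (OH trans to the side chain) | O[C@@H]1C(C)=CC(C)(C)[C@@H](C/C=C(\C)CO[Si](C)(C)C(C)(C)C)C1 | intermediate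
31 | tributyl({[(1S,5S)-5-[(2E)-4-{[tert-butyl(dimethyl)silyl]oxy}-3-methylbut-2-en-1-yl]-2,4,4-trimethylcyclohex-2-en-1-yl]oxy}methyl)stannane | CCCC[Sn](CCCC)(CCCC)CO[C@@H]1C(C)=CC(C)(C)[C@@H](C/C=C(\C)CO[Si](C)(C)C(C)(C)C)C1 | intermediate
32 | ({[(1S,5S)-5-[(2E)-4-{[tert-butyl(dimethyl)silyl]oxy}-3-methylbut-2-en-1-yl]-2,4,4-trimethylcyclohex-2-en-1-yl]oxy}methyl)lithium | [Li]CO[C@@H]1C(C)=CC(C)(C)[C@@H](C/C=C(\C)CO[Si](C)(C)C(C)(C)C)C1 | intermediate
33 | {(1S,5R)-5-[(2E)-4-{[tert-butyl(dimethyl)silyl]oxy}-3-methylbut-2-en-1-yl]-2,6,6-trimethylcyclohex-2-en-1-yl}methanol (CH2OH trans to the side chain) | CC(C)(C)[Si](C)(C)OC/C(C)=C/C[C@H]1CC=C(C)[C@H](CO)C1(C)C | intermediate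
34 | 5-[({(1S,5R)-5-[(2E)-4-{[tert-butyl(dimethyl)silyl]oxy}-3-methylbut-2-en-1-yl]-2,6,6-trimethylcyclohex-2-en-1-yl}methyl)sulfanyl]-1-phenyl-1H-tetrazole | CC(C)(C)[Si](C)(C)OC/C(C)=C/C[C@H]1CC=C(C)[C@H](CSc2nnnn2-c2ccccc2)C1(C)C | intermediate
35 | 5-[({(1S,5R)-5-[(2E)-4-{[tert-butyl(dimethyl)silyl]oxy}-3-methylbut-2-en-1-yl]-2,6,6-trimethylcyclohex-2-en-1-yl}methyl)sulfonyl]-1-phenyl-1H-tetrazole | CC(C)(C)[Si](C)(C)OC/C(C)=C/C[C@H]1CC=C(C)[C@H](CS(=O)(=O)c2nnnn2-c2ccccc2)C1(C)C | intermediate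
36 | potassium α-sulfonyl carbanion of 35 | CC(C)(C)[Si](C)(C)OC/C(C)=C/C[C@H]1CC=C(C)[C@H](C([K])S(=O)(=O)c2nnnn2-c2ccccc2)C1(C)C | intermediate
37 | tert-butyl(dimethyl){[(2E)-2-methyl-4-{(1R,5S)-4,6,6-trimethyl-5-[(1E,3E)-3-methyl-6-(trimethylsilyl)hexa-1,3-dien-5-yn-1-yl]cyclohex-3-en-1-yl}but-2-en-1-yl]oxy}silane | CC(C)(C)[Si](C)(C)OC/C(C)=C/C[C@H]1CC=C(C)[C@H](/C=C/C(C)=C/C#C[Si](C)(C)C)C1(C)C | intermediate
38 | tert-butyl(dimethyl){[(2E)-2-methyl-4-{(1R,5S)-4,6,6-trimethyl-5-[(1E,3E)-3-methylhexa-1,3-dien-5-yn-1-yl]cyclohex-3-en-1-yl}but-2-en-1-yl]oxy}silane (ring B C21 dienyne; carotenoid 2'R,6'S) | CC(C)(C)[Si](C)(C)OC/C(C)=C/C[C@H]1CC=C(C)[C@H](/C=C/C(C)=C/C#C)C1(C)C | intermediate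
39 | (E)-alkenylzirconocene chloride from 38, zirconium on C12' | CC(C)(C)[Si](C)(C)OC/C(C)=C/C[C@H]1CC=C(C)[C@H](/C=C/C(C)=C/C=C/[Zr](Cl)(C2C=CC=C2)C2C=CC=C2)C1(C)C | intermediate
40 | O-tert-butyl(dimethyl)silyl ether of the target | CC(C)=CC[C@H]1CC=C(C)[C@@H](/C=C/C(C)=C/C=C/C(C)=C/C=C/C=C(C)/C=C/C=C(C)/C=C/[C@H]2C(C)=CC[C@H](C/C=C(\C)CO[Si](C)(C)C(C)(C)C)C2(C)C)C1(C)C | intermediate
41 | (2S,6R,2'R,6'S)-2'-[(2E)-4-hydroxy-3-methylbut-2-en-1-yl]-2-(3-methylbut-2-en-1-yl)-ε,ε-carotene, all-E (CNP0304855.1) | CC(C)=CC[C@H]1CC=C(C)[C@@H](/C=C/C(C)=C/C=C/C(C)=C/C=C/C=C(C)/C=C/C=C(C)/C=C/[C@H]2C(C)=CC[C@H](C/C=C(\C)CO)C2(C)C)C1(C)C | target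

**Summary**

Total step count: 27.
Longest linear sequence: 14 steps (steps 1, 3, 4 and 17 to 27, from 1 to 41).

Steps most likely to fail:

Step 3. Uncatalysed 1,2-addition of the Grignard reagent to the carbonyl may compete, the enantiotopic faces of the dienone may be poorly discriminated, or the methylated arm may be attacked, when the alkyl group is added next to the quaternary carbon. The fallback sets out from 2. Hosomi–Sakurai allylation (allyltrimethylsilane, TiCl4, CH2Cl2, −78 °C) would give racemic 5-allyl-2,4,4-trimethylcyclohex-2-en-1-one F1. Cross-metathesis with 2-methylbut-2-ene (second-generation Grubbs catalyst) would give racemic 2,4,4-trimethyl-5-(3-methylbut-2-en-1-yl)cyclohex-2-en-1-one F2. Reagent-controlled CBS reduction of F2 with the (S)-oxazaborolidine and catecholborane would turn the two enantiomers into diastereomeric (1R)-alcohols, 8 and (1R,5R)-2,4,4-trimethyl-5-(3-methylbut-2-en-1-yl)cyclohex-2-en-1-ol F3, to be separated by chromatography. The route is rejoined at 8; for steps 17 onward part of 8 would be oxidised back to 7 with MnO2.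

Step 7. In the cis series the [2,3]-shift needs the C1–O bond pseudo-axial, which also forces the prenyl group axial, so protonation of the carbanion or a [1,2]-shift may compete. The fallback sets out from 8. Phenyl isocyanate would give (1R,5S)-2,4,4-trimethyl-5-(3-methylbut-2-en-1-yl)cyclohex-2-en-1-yl N-phenylcarbamate F4. Copper-mediated syn-SN2' substitution of the deprotonated carbamate (n-BuLi, CuI, then (i-PrO)Me2SiCH2MgCl, THF) would deliver the silylmethyl group to C3 on the face of the carbamate and give {[(1R,5S)-2,6,6-trimethyl-5-(3-methylbut-2-en-1-yl)cyclohex-2-en-1-yl]methyl}(dimethyl)(propan-2-yloxy)silane F5. Tamao oxidation (H2O2, KF, KHCO3, THF/MeOH) comes back to the route at 11.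

Step 19. The double stereodifferentiation is mismatched: diastereoselectivity may erode when the catalyst has to override the substrate's cis preference. The fallback sets out from 29. Luche reduction (NaBH4, CeCl3·7H2O) would give the cis alcohol (1R,5S)-5-[(2E)-4-{[tert-butyl(dimethyl)silyl]oxy}-3-methylbut-2-en-1-yl]-2,4,4-trimethylcyclohex-2-en-1-ol F6. Mitsunobu inversion with 4-nitrobenzoic acid (PPh3, DIAD) would give (1S,5S)-5-[(2E)-4-{[tert-butyl(dimethyl)silyl]oxy}-3-methylbut-2-en-1-yl]-2,4,4-trimethylcyclohex-2-en-1-yl 4-nitrobenzoate F7. Methanolysis (K2CO3, MeOH) comes back to the route at 30.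

**Further compounds**

F1 | step 3 | racemic 5-allyl-2,4,4-trimethylcyclohex-2-en-1-one | O=C1C(C)=CC(C)(C)C(CC=C)C1
F2 | step 3 | racemic 2,4,4-trimethyl-5-(3-methylbut-2-en-1-yl)cyclohex-2-en-1-one | O=C1C(C)=CC(C)(C)C(CC=C(C)C)C1
F3 | step 3 | (1R,5R)-2,4,4-trimethyl-5-(3-methylbut-2-en-1-yl)cyclohex-2-en-1-ol | O[C@H]1C(C)=CC(C)(C)[C@H](CC=C(C)C)C1
F4 | step 7 | (1R,5S)-2,4,4-trimethyl-5-(3-methylbut-2-en-1-yl)cyclohex-2-en-1-yl N-phenylcarbamate | O=C(Nc1ccccc1)O[C@H]1C(C)=CC(C)(C)[C@@H](CC=C(C)C)C1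
F5 | step 7 | {[(1R,5S)-2,6,6-trimethyl-5-(3-methylbut-2-en-1-yl)cyclohex-2-en-1-yl]methyl}(dimethyl)(propan-2-yloxy)silane | CC(C)=CC[C@H]1CC=C(C)[C@@H](C[Si](C)(C)OC(C)C)C1(C)C
F6 | step 19 | (1R,5S)-5-[(2E)-4-{[tert-butyl(dimethyl)silyl]oxy}-3-methylbut-2-en-1-yl]-2,4,4-trimethylcyclohex-2-en-1-ol | O[C@H]1C(C)=CC(C)(C)[C@@H](C/C=C(\C)CO[Si](C)(C)C(C)(C)C)C1
F7 | step 19 | (1S,5S)-5-[(2E)-4-{[tert-butyl(dimethyl)silyl]oxy}-3-methylbut-2-en-1-yl]-2,4,4-trimethylcyclohex-2-en-1-yl 4-nitrobenzoate | O=C(O[C@@H]1C(C)=CC(C)(C)[C@@H](C/C=C(\C)CO[Si](C)(C)C(C)(C)C)C1)c1ccc(cc1)[N+](=O)[O-]
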